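**Retrosynthetic overview**
1. Target 6 ⇒ 4: the C7=C8 bond comes from loss of AcOH across C8–O/C7–H of a tertiary 8α-acetate, followed by correction of the alkene position.
2. 4 ⇒ 3: the C15–O bond and the 13E alkene come from a 1,3-acetoxy shift of the tertiary allylic 13-acetate.
3. 3 ⇒ 2: three O-acetylations.
4. 2 ⇒ 1: the C3–O bond comes from site- and stereoselective enzymatic C–H hydroxylation of (−)-sclareol; this is the key step and sets the only new stereocentre.
5. Rings: none is formed. The trans-decalin with C5, C9 and C10 is carried intact from sclareol, and no C–C bond is made anywhere.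

Assumption: the target is read as (13E)-3β,15-diacetoxylabda-7,13-diene of the normal labdane series (5α-H, 9α-H, 10β-CH3), and a route from the bulk chiral-pool diterpene (−)-sclareol is taken as a synthesis from commercial materials.

**Step 1**
Reactants: 1 (−)-sclareol ((13R)-labd-14-ene-8α,13-diol)
Product: 2 3β-hydroxysclareol ((13R)-labd-14-ene-3β,8α,13-triol)
Conditions: engineered P450BM3 C3-hydroxylase (cell lysate), NADP+ (cat.), glucose dehydrogenase, D-glucose, air, KPi pH 8.0, 25 °C
Reagents that add atoms: dioxygen, O=O
Why: P450 C–H hydroxylation (compound I hydrogen abstraction/oxygen rebound): BM3 variants of this kind are established C3-hydroxylases for the sclareolide/sclareol A ring, the pocket presenting the equatorial 3β-H to the ferryl oxygen so that OH is delivered with retention to give the 3β (3S) alcohol, while the tertiary alcohols and the vinyl group are untouched.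

**Step 2**
Reactants: 2 3β-hydroxysclareol
Product: 3 (13R)-labd-14-ene-3β,8α,13-triyl triacetate
Conditions: AcCl, PhNMe2, CH2Cl2, 0 °C → rt
Reagents that add atoms: acetyl chloride, CC(Cl)=O
Why: Exhaustive O-acetylation with AcCl/N,N-dimethylaniline (acylammonium/ketene acylation) is the standard buffered method that esterifies sclareol's two tertiary alcohols without ionising the tertiary allylic centre, and no stereocentre is affected.

**Step 3**
Reactants: 3 (13R)-labd-14-ene-3β,8α,13-triyl triacetate
Product: 4 (13E)-labd-13-ene-3β,8α,15-triyl triacetate
Conditions: PdCl2(MeCN)2 (5 mol%), THF, rt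
Reagents that add atoms: none
Why: Overman-type Pd(II)-catalysed [3,3] allylic acetate rearrangement (carbonyl oxygen adds to the Pd-bound C15, then Pd/C13–O anti-elimination) runs downhill from tertiary acetate/vinyl to primary acetate/trisubstituted alkene; the chair 1,3-dioxanium with the C12 chain equatorial makes 13E the major isomer (about 4:1 expected, the Z isomer being removed on AgNO3–silica and re-equilibrated), and the 3- and 8-acetates are inert.

**Step 4**
Reactants: 4 (13E)-labd-13-ene-3β,8α,15-triyl triacetate
Product: 6 (13E)-labda-7,13-diene-3β,15-diyl diacetate (target), via exocyclic Δ8(17) isomer 5 (not isolated)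
Conditions: 2,4,6-collidine, 170 °C; evaporate; then Co(salen-tBu,tBu)Cl (3 mol%), PhSiH3 (6 mol%), PhH, rt
Reagents that add atoms: none
Why: Proposed new method: a one-flask regioconvergent dehydroacetoxylation, in which hot collidine eliminates AcOH from the strained tertiary 8α-acetate (E1/Ei-like, driven by relief of the C17/C20 1,3-diaxial strain) to the kinetic Δ8(17)/Δ7 olefins without touching the secondary and primary allylic acetates, and Co(III)–H then adds H• reversibly only to the 1,1-disubstituted alkene to give the C8 radical, from which the bulky Co(II) removes the unhindered C7–H and not the C9–H flanked by C10 and the side chain, the trisubstituted Δ7 and 13E alkenes being inert to further MHAT so that the material funnels to 6 without touching a stereocentre; the closest known reaction types are collidine thermolysis of tertiary acetates and Shenvi-type Co(salen)/PhSiH3 alkene transposition, whose use as an elimination-correcting relay and whose C7/C9 selectivity on a labd-8(17)-ene carrying an allylic acetate are untested.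

**Compound list**
1 | (−)-sclareol, (13R)-labd-14-ene-8α,13-diol | C=C[C@](C)(O)CC[C@H]1[C@](C)(O)CC[C@H]2C(C)(C)CCC[C@]12C | starting material
2 | 3β-hydroxysclareol, (13R)-labd-14-ene-3β,8α,13-triol | C=C[C@](C)(O)CC[C@H]1[C@](C)(O)CC[C@H]2C(C)(C)[C@@H](O)CC[C@]12C | intermediate
3 | (13R)-labd-14-ene-3β,8α,13-triyl triacetate | C=C[C@](C)(OC(C)=O)CC[C@H]1[C@](C)(OC(C)=O)CC[C@H]2C(C)(C)[C@@H](OC(C)=O)CC[C@]12C | intermediate
4 | (13E)-labd-13-ene-3β,8α,15-triyl triacetate | CC(=O)OC/C=C(\C)CC[C@H]1[C@](C)(OC(C)=O)CC[C@H]2C(C)(C)[C@@H](OC(C)=O)CC[C@]12C | intermediate
5 | (13E)-labda-8(17),13-diene-3β,15-diyl diacetate (exocyclic isomer, not isolated) | CC(=O)OC/C=C(\C)CC[C@H]1C(=C)CC[C@H]2C(C)(C)[C@@H](OC(C)=O)CC[C@]12C | intermediate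
6 | (13E)-labda-7,13-diene-3β,15-diyl diacetate | CC(=O)OC/C=C(\C)CC[C@H]1C(C)=CC[C@H]2C(C)(C)[C@@H](OC(C)=O)CC[C@]12C | target

**Totals and risks**
Total step count: 4. Longest linear sequence: 4 (fully linear from 1).

Step 4, the proposed new step, is the most likely to fail. The collidine elimination has precedent for 8α-acetoxylabdanes, but the MHAT stage could stall on residual collidine/acetic acid, could remove the C9–H to give the Δ8 isomer, or the C8 radical could cyclise 6-endo onto the 13-ene. The fallback uses known, closed-shell chemistry in separate operations. It sets out from 4: the collidine thermolysis is run as its own worked-up step, and argentation chromatography separates the Δ7 isomer 6 that forms directly from the exocyclic isomer 5. Isolated 5 is then isomerised with RhCl3·3H2O (5 mol%) in EtOH–CHCl3 at 70 °C, the classical rhodium-hydride migration of an exocyclic methylene into the ring, and purified again on AgNO3–silica. The fallback comes back to the route at 6. New compounds on this path: none F0.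

Step 1 may fail on preparative scale through low turnover, poor substrate solubility or competing hydroxylation at other A-/B-ring positions. The fallback is a classical whole-organism biotransformation. It sets out from 1: sclareol is fed to growing cultures of a 3β-hydroxylating mould, and the 3β-alcohol is isolated by chromatography from the other hydroxysclareols. It comes back to the route at 2. New compounds on this path: none F0.

Step 3 may give an unsatisfactory E:Z ratio, because the chair transition state distinguishes only a methyl from a CH2R group. The fallback is an enzymatic geometric resolution with recycling. It sets out from 4 as the unseparated E/Z mixture: an E-selective lipase (CAL-B, MTBE/phosphate buffer) hydrolyses the primary allylic acetate of the 13E isomer faster, giving (13E)-3β,8α-diacetoxylabd-13-en-15-ol F1. This alcohol separates easily on ordinary silica from the unreacted 13Z triacetate, which is returned to the PdCl2(MeCN)2 equilibration. Ac2O/pyridine then converts the alcohol into geometrically pure material, so the fallback comes back to the route at 4.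

**Further compounds**
F0 | step 4 | none | none
F0 | step 1 | none | none
F1 | step 3 | (13E)-3β,8α-diacetoxylabd-13-en-15-ol | OC/C=C(\C)CC[C@H]1[C@](C)(OC(C)=O)CC[C@H]2C(C)(C)[C@@H](OC(C)=O)CC[C@]12C
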